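The data come from a simulation with constants of no real substance.

Slowness is what you reckon with here: solid electrophile crawls into solution, and each dissolved molecule then waits for nucleophile before it counts as reacted.

all flasks: solid electrophile 0.20 M; gas 11 mM (held)
- green: free base 0.27 M; run made earlier
- teal: free base 0.26 M; run made earlier
- alpha: free base 0.240 M; time 2.5 min
- epsilon: free base 0.310 M; time 2.5 min

| run | time / s | solid electrophile / % | product / % |
|---|---|---|---|
| green | 10.0 | 97.0 | 0.3 |
| green | 15.0 | 96.9 | 0 |
| green | 30.0 | 92.3 | 0.8 |
| green | 80.0 | 81.2 | 5.3 |
| teal | 10.0 | 97.5 | 0.3 |
| teal | 25.0 | 93.4 | 0.3 |
| teal | 50.0 | 86.5 | 1.6 |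
| teal | 80.0 | 81.0 | 4.7 |

(each reading ± 0.5 percentage points)

- for acid set free the idle adduct is counted in
- as a solid, counted per litre of solution: solid electrophile
- at the start none of nucleophile is dissolved
- the numbers in the tables scatter with a standard deviation of 0.5 percentage points
- on the list of suspects stand: electrophile + nucleophile -> acid set free + product; solid electrophile <-> electrophile; nucleophile + acid set free <-> idle adduct; gas <-> nucleophile; acid set free + free base <-> salt of the base; nucleophile + acid set free <-> protonated nucleophile
- at the start none of the solid electrophile is in solution
- what has only dissolved of solid electrophile counts as not reacted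

1. part of the solid electrophile that has reacted (what has only dissolved counts as not reacted) at the end, alpha
2. part of the solid electrophile that has reacted (what has only dissolved counts as not reacted) at the end, epsilon
3. what raising the concentration of free base from its lowest to its highest value here does to the part of the solid electrophile that has reacted (what has only dissolved counts as not reacted) (changes below 5 percentage points count as none) (it falls / no change / it rises)

Read the solid column first. By 80.0 s, green and teal have lost 18.9% on average, so the solid dissolved per litre per second, the crawl s, comes to 0.472 mM s⁻¹.

Now set the product column beside it. At 30.0 s, green has lost 7.70% of its solid but shows 0.8% product, so dissolved molecules are waiting. At 80.0 s, mean product is 5.00%, which leaves a dissolved stock of 13.9%. Take that stock as rising evenly from nothing, divide its mean by the rate of product formation, and you get a mean wait τ of 111 s, the inverse of a pseudo-first-order constant. I take s and τ, both read from scattered readings, as steady, with the gas held at 11 mM.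

Feed s into a stock draining with τ. The stock standing at time t is s·τ times one minus e^(−t/τ), and the rest of s·t has reacted. At 2.5 min, that is 0.0320 M, or 16.0% of the charge, in alpha and epsilon alike. Green and teal hold 0.27 M and 0.26 M of free base, too close together to say much of the trend. Each molecule reacted sets free one acid, and my expectation of no change rests on that 0.0320 M of acid set free being less than the 0.240 M of free base.

The forecast gave 13% (10% to 18%) for alpha, 13% (10% to 18%) for epsilon and no change, lower than my figure: “Conversion is therefore limited by dissolution and gas, not base”.

The flask gives 14.1% in alpha and 14.1% in epsilon, so no change, with a shift of 0.011 percentage points.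

    electrophile + nucleophile → acid set free + product (k = 0.730 M⁻¹ s⁻¹)
    solid electrophile ⇌ electrophile, rate k2*(cs2 - [electrophile]) while solid is left; crystals form when [electrophile] > cs2 (solubility = 0.170 M, k = 0.00320 s⁻¹)
    nucleophile + acid set free ⇌ idle adduct, settled at all times (K = 220 M⁻¹)
    gas ⇌ nucleophile, rate k4*(csat - [nucleophile]) (kL = 0.460 s⁻¹)
    acid set free + free base ⇌ salt of the base (K = 9.40 M⁻¹, k = 2.30 M⁻¹ s⁻¹)
    nucleophile + acid set free ⇌ protonated nucleophile, settled at all times (K = 1900 M⁻¹)

My reckoning stands 1.9 points high in alpha and epsilon. Alpha stands this low partly because of the low solubility of electrophile, which also sets how fast it dissolves, and partly because of the early reading: without the first it reaches 57.3%, and at 25.0 min it reaches >99.9%. Reading alpha at 1.90 min or 3.05 min shifts its answer by 5 points. Take a flask like epsilon with 0.34 M of solid electrophile: the same s and τ give 0.0320 M reacted, 9.41% of its charge, and it gives 8.32%.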